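The strategy takes ring C apart around its carbonyl carbon C4. One palladium-catalysed, one-flask operation joins an aryl iodide, carbon monoxide and a terminal arylacetylene. It forms C4a–C4, C4–C3 and O1–C2, and so builds the whole pyranone. The feature exploited is that in ring A only C4a lacks oxygen. C4a lies on the C4a–C7 mirror axis between two identical oxygens (future O1 and 5-OH), so one iodine at C4a fixes ring C with no regiochemical choice. The precursor is the 2-iodoresorcinol bearing OMe, OBn, OMe on its other three carbons, handled as its diacetate to tame its electron richness. Its partner is 2,4-bis(benzyloxy)-5-methoxyphenylacetylene.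

Key step: step 8

Remark: the target has no stereocentre and no configurationally stable axis, so it is achiral and no enantiomer has to be selected. The only stereocentres of the route (racemic epoxide 18) vanish in the flask in which they form.

Step 1
Reactants: 1 2,6-dimethoxyphenol (syringol)
Product: 2 2-(benzyloxy)-1,3-dimethoxybenzene
Conditions: BnBr, K2CO3, DMF, 60 °C
Reagents that add atoms: benzyl bromide BrCc1ccccc1
Why: Williamson ether synthesis on the only hydroxyl, which marks the future 7-OH with a group that falls in the final hydrogenolysis.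

Step 2
Reactants: 2 2-(benzyloxy)-1,3-dimethoxybenzene
Product: 3 3-(benzyloxy)-1,5-dibromo-2,4-dimethoxybenzene
Conditions: NBS (2.1 equiv), MeCN, 0 °C → rt, dark
Reagents that add atoms: N-bromosuccinimide O=C1CCC(=O)N1Br
Why: Electrophilic aromatic bromination, in which the two equivalent positions that are ortho to one methoxy and para to the other are far more activated than the carbon para to the twisted central benzyloxy group, so that carbon should stay C–H between the two bromines.

Step 3
Reactants: 3 3-(benzyloxy)-1,5-dibromo-2,4-dimethoxybenzene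
Product: 5 5-(benzyloxy)-4,6-dimethoxybenzene-1,3-diol, via bis(pinacol boronate) 4 (not isolated)
Conditions: B2pin2 (2.6 equiv), PdCl2(dppf) (5 mol %), KOAc, dioxane, 90 °C; then 30% aq H2O2, THF–pH 7 buffer, 0 °C → rt, argon
Reagents that add atoms: hydrogen peroxide OO; bis(pinacolato)diboron CC1(C)OB(OC1(C)C)B1OC(C)(C)C(C)(C)O1 (boron stays only in intermediate 4)
Why: Double Miyaura borylation followed by ipso-oxidation of the C–B bonds, feasible because both symmetry-equivalent C–Br bonds carry only one ortho substituent and because neutral peroxide turns aryl boronates into phenols by 1,2-aryl migration without touching the ethers.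

Step 4
Reactants: 5 5-(benzyloxy)-4,6-dimethoxybenzene-1,3-diol
Product: 7 5-(benzyloxy)-2-iodo-4,6-dimethoxy-1,3-phenylene diacetate, via free iodoresorcinol 6 (not isolated)
Conditions: NIS (1.0 equiv), MeCN, −10 → 0 °C, dark; then Ac2O, pyridine, DMAP (cat.), 0 °C → rt
Reagents that add atoms: N-iodosuccinimide O=C1CCC(=O)N1I; acetic anhydride CC(=O)OC(C)=O
Why: Electrophilic aromatic iodination at the one remaining ring C–H, ortho to both hydroxyls and para to the benzyloxy group, is followed in the same flask by DMAP-catalysed O-acetylation, so the oxidation- and deiodination-prone 6 is never stored.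

Step 5
Reactants: 8 2,4,5-trimethoxybenzaldehyde
Product: 9 2,4-dihydroxy-5-methoxybenzaldehyde
Conditions: AlCl3 (4 equiv), CH2Cl2, 0 °C → rt; ice-water quench
Reagents that add atoms: none
Why: Lewis-acid aryl methyl ether cleavage, in which AlCl3 bound to the formyl oxygen activates only the two methoxy groups conjugated with it (the ortho one through a six-membered chelate, the para one as a vinylogous ester), so chloride should remove these two methyl groups while the non-conjugated 5-OMe stays.

Step 6
Reactants: 9 2,4-dihydroxy-5-methoxybenzaldehyde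
Product: 10 2,4-bis(benzyloxy)-5-methoxybenzaldehyde
Conditions: BnBr (2.4 equiv), K2CO3, DMF, 60 °C
Reagents that add atoms: benzyl bromide BrCc1ccccc1
Why: Double Williamson ether synthesis, with warming in a polar aprotic solvent to alkylate the hydrogen-bonded 2-OH as well.

Step 7
Reactants: 10 2,4-bis(benzyloxy)-5-methoxybenzaldehyde; 11 dimethyl (1-diazo-2-oxopropyl)phosphonate
Product: 12 1,5-bis(benzyloxy)-2-ethynyl-4-methoxybenzene
Conditions: K2CO3, MeOH–THF, 0 °C → rt
Reagents that add atoms: dimethyl (1-diazo-2-oxopropyl)phosphonate COP(=O)(OC)C(=[N+]=[N-])C(C)=O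
Why: Ohira–Bestmann homologation, in which methanolysis of 11 releases the diazomethylphosphonate anion, this olefinates the non-enolisable aldehyde, and the diazoalkene loses N2 with a 1,2-hydrogen shift to the terminal alkyne under conditions too mild to disturb the ethers.

Step 8
Reactants: 7 5-(benzyloxy)-2-iodo-4,6-dimethoxy-1,3-phenylene diacetate; 12 1,5-bis(benzyloxy)-2-ethynyl-4-methoxybenzene; 13 carbon monoxide
Product: 16 7,2',4'-tris(benzyloxy)-5-hydroxy-6,8,5'-trimethoxyflavone, via ynone diacetate 14 (not isolated), via diethylamino enaminone 15 (not isolated)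
Conditions: PdCl2(dppf) (5 mol %), Et3N (3 equiv), CO (5 bar), THF, 50 °C, no Cu; then vent, Et2NH (10 equiv), 50 °C, same flask
Reagents that add atoms: carbon monoxide [C-]#[O+]; diethylamine CCNCC (nitrogen stays only in intermediate 15)
Why: Pd(0) inserts into the C–I bond of 7, CO migrates in to give the aroylpalladium species (C4a–C4), and base-assisted alkynyl transfer from 12 with reductive elimination gives ynone 14 (C4–C3); diethylamine added afterwards removes both acetyl groups, adds to the ynone to give enaminone 15, and is expelled when a freed phenol attacks C2 (O1–C2). The closest known reaction type is the palladium-catalysed carbonylative Sonogashira coupling–cyclisation of 2-iodophenols or their acetates with terminal arylacetylenes to flavones. Ring C closes by a 6-endo-trig addition–elimination on the enaminone (formally 6-endo-dig on the ynone), and no stereocentre is created. Flavone rather than aurone is secured because in 15 only the amine-bearing β-carbon is electrophilic, so 5-exo attack at the α-carbon has no driving force, and the mirror symmetry of ring A makes both phenols give the same product, the spectator ending as the chelated 5-OH. CO uptake rather than direct alkynylation and benzofuran formation is favoured by leaving out copper, by CO overpressure and by the fast migration of an electron-rich, doubly ortho-substituted aryl group, while amide formation is avoided because the secondary amine arrives only after CO has been vented. The acetates make the iodide less electron-rich for oxidative addition, shield it from oxidation and deiodination, and keep the phenols silent until the ynone exists.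

Step 9
Reactants: 16 7,2',4'-tris(benzyloxy)-5-hydroxy-6,8,5'-trimethoxyflavone
Product: 17 5,7,2',4'-tetrakis(benzyloxy)-6,8,5'-trimethoxyflavone
Conditions: BnBr, K2CO3, KI (cat.), DMF, 70 °C
Reagents that add atoms: benzyl bromide BrCc1ccccc1
Why: Williamson ether synthesis on the chelated 5-OH, the only acidic site left, which removes the free phenol that the dioxirane of the next step would otherwise oxidise.

Step 10
Reactants: 17 5,7,2',4'-tetrakis(benzyloxy)-6,8,5'-trimethoxyflavone
Product: 19 5,7,2',4'-tetrakis(benzyloxy)-3-hydroxy-6,8,5'-trimethoxyflavone, via flavone 2,3-epoxide 18 (not isolated)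
Conditions: DMDO (acetone solution, 3 equiv), CH2Cl2, 0 °C → rt; then p-TsOH (cat.), CH2Cl2, rt
Reagents that add atoms: dimethyldioxirane CC1(C)OO1
Why: Dioxirane epoxidation of the enol-ether-like C2=C3 bond, followed by acid-catalysed opening at C2 (cation stabilised by O1 and the aryl ring) and loss of H3, is the known flavone-to-flavonol conversion that tolerates benzyl ethers, and the two stereocentres of racemic 18 disappear on rearomatisation.

Step 11
Reactants: 19 5,7,2',4'-tetrakis(benzyloxy)-3-hydroxy-6,8,5'-trimethoxyflavone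
Product: 20 5,7,2',4'-tetrakis(benzyloxy)-3,6,8,5'-tetramethoxyflavone
Conditions: MeI, K2CO3, acetone, reflux
Reagents that add atoms: iodomethane CI
Why: Williamson O-methylation of the enolic 3-OH, which is the only free hydroxyl in the molecule.

Step 12
Reactants: 20 5,7,2',4'-tetrakis(benzyloxy)-3,6,8,5'-tetramethoxyflavone
Product: 21 5,7,2',4'-tetrahydroxy-3,6,8,5'-tetramethoxyflavone (target)
Conditions: H2 (1 atm), 10% Pd/C, EtOAc–MeOH, rt
Reagents that add atoms: none
Why: Catalytic hydrogenolysis should cleave all four aryl benzyl ethers at once, while the methyl ethers and the tetrasubstituted C2=C3 bond of the 3-methoxychromone are inert at atmospheric pressure.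

Compound list
1 | 2,6-dimethoxyphenol (syringol) | COc1cccc(OC)c1O | starting material
2 | 2-(benzyloxy)-1,3-dimethoxybenzene | COc1cccc(OC)c1OCc1ccccc1 | intermediate
3 | 3-(benzyloxy)-1,5-dibromo-2,4-dimethoxybenzene | COc1c(Br)cc(Br)c(OC)c1OCc1ccccc1 | intermediate
4 | 3-(benzyloxy)-2,4-dimethoxy-1,5-bis(4,4,5,5-tetramethyl-1,3,2-dioxaborolan-2-yl)benzene | COc1c(B2OC(C)(C)C(C)(C)O2)cc(B2OC(C)(C)C(C)(C)O2)c(OC)c1OCc1ccccc1 | intermediate (not isolated)
5 | 5-(benzyloxy)-4,6-dimethoxybenzene-1,3-diol | COc1c(O)cc(O)c(OC)c1OCc1ccccc1 | intermediate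
6 | 5-(benzyloxy)-2-iodo-4,6-dimethoxybenzene-1,3-diol | COc1c(O)c(I)c(O)c(OC)c1OCc1ccccc1 | intermediate (not isolated)
7 | 5-(benzyloxy)-2-iodo-4,6-dimethoxy-1,3-phenylene diacetate | COc1c(OC(C)=O)c(I)c(OC(C)=O)c(OC)c1OCc1ccccc1 | intermediate
8 | 2,4,5-trimethoxybenzaldehyde | COc1cc(OC)c(C=O)cc1OC | starting material
9 | 2,4-dihydroxy-5-methoxybenzaldehyde | COc1cc(C=O)c(O)cc1O | intermediate
10 | 2,4-bis(benzyloxy)-5-methoxybenzaldehyde | COc1cc(C=O)c(OCc2ccccc2)cc1OCc1ccccc1 | intermediate
11 | dimethyl (1-diazo-2-oxopropyl)phosphonate (Ohira–Bestmann reagent) | COP(=O)(OC)C(=[N+]=[N-])C(C)=O | starting material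
12 | 1,5-bis(benzyloxy)-2-ethynyl-4-methoxybenzene | C#Cc1cc(OC)c(OCc2ccccc2)cc1OCc1ccccc1 | intermediate
13 | carbon monoxide | [C-]#[O+] | starting material
14 | 5-(benzyloxy)-2-{3-[2,4-bis(benzyloxy)-5-methoxyphenyl]prop-2-ynoyl}-4,6-dimethoxy-1,3-phenylene diacetate | COc1c(OC(C)=O)c(C(=O)C#Cc2cc(OC)c(OCc3ccccc3)cc2OCc2ccccc2)c(OC(C)=O)c(OC)c1OCc1ccccc1 | intermediate (not isolated)
15 | (E)-1-[4-(benzyloxy)-2,6-dihydroxy-3,5-dimethoxyphenyl]-3-[2,4-bis(benzyloxy)-5-methoxyphenyl]-3-(diethylamino)prop-2-en-1-one (geometry without consequence for the closure) | CCN(CC)/C(=C/C(=O)c1c(O)c(OC)c(OCc2ccccc2)c(OC)c1O)c1cc(OC)c(OCc2ccccc2)cc1OCc1ccccc1 | intermediate (not isolated)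
16 | 7,2',4'-tris(benzyloxy)-5-hydroxy-6,8,5'-trimethoxyflavone | COc1cc(-c2cc(=O)c3c(O)c(OC)c(OCc4ccccc4)c(OC)c3o2)c(OCc2ccccc2)cc1OCc1ccccc1 | intermediate
17 | 5,7,2',4'-tetrakis(benzyloxy)-6,8,5'-trimethoxyflavone | COc1cc(-c2cc(=O)c3c(OCc4ccccc4)c(OC)c(OCc4ccccc4)c(OC)c3o2)c(OCc2ccccc2)cc1OCc1ccccc1 | intermediate
18 | 2,3-epoxide of 17, i.e. 4,6-bis(benzyloxy)-1a-[2,4-bis(benzyloxy)-5-methoxyphenyl]-3,5-dimethoxy-1a,7a-dihydro-7H-oxireno[2,3-b]chromen-7-one (racemic, cis-fused by necessity, one enantiomer drawn) | O=C1[C@H]2O[C@@]2(c2cc(OC)c(OCc3ccccc3)cc2OCc2ccccc2)Oc2c(OC)c(OCc3ccccc3)c(OC)c(OCc3ccccc3)c21 | intermediate (not isolated)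
19 | 5,7,2',4'-tetrakis(benzyloxy)-3-hydroxy-6,8,5'-trimethoxyflavone | COc1cc(-c2oc3c(OC)c(OCc4ccccc4)c(OC)c(OCc4ccccc4)c3c(=O)c2O)c(OCc2ccccc2)cc1OCc1ccccc1 | intermediate
20 | 5,7,2',4'-tetrakis(benzyloxy)-3,6,8,5'-tetramethoxyflavone | COc1cc(-c2oc3c(OC)c(OCc4ccccc4)c(OC)c(OCc4ccccc4)c3c(=O)c2OC)c(OCc2ccccc2)cc1OCc1ccccc1 | intermediate
21 | 5,7,2',4'-tetrahydroxy-3,6,8,5'-tetramethoxyflavone (achiral) | COc1cc(-c2oc3c(OC)c(O)c(OC)c(O)c3c(=O)c2OC)c(O)cc1O | target

Total step count: 12. Longest linear sequence: 9 steps (steps 1–4 and 8–12).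

Steps most likely to fail

1. Step 8. Oxidative addition at the crowded C–I bond may be too slow. Reductive loss of iodine, premature acetate cleavage or alkynylation without CO uptake could then overtake the carbonylative path. The fallback builds ring C by the classical chalcone route, without palladium or CO. It sets out from 5 and 10 and comes back at 16.
   - Friedel–Crafts C-acetylation of 5 at its single free ring carbon (Ac2O, BF3·OEt2, 0 °C → rt, then brief K2CO3/MeOH to remove any O-acetate) should give 1-[4-(benzyloxy)-2,6-dihydroxy-3,5-dimethoxyphenyl]ethan-1-one F1.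
   - Claisen–Schmidt condensation of this ketone with 10 (KOH, EtOH, rt) should give (E)-1-[4-(benzyloxy)-2,6-dihydroxy-3,5-dimethoxyphenyl]-3-[2,4-bis(benzyloxy)-5-methoxyphenyl]prop-2-en-1-one F2.
   - Oxidative cyclisation (I2 cat., DMSO, 110–120 °C) closes the pyranone to 16. The symmetry of ring A again removes any choice between the two phenols.

2. Step 10. The dioxirane may oxidise the electron-rich rings or benzylic C–H bonds faster than the twisted C2=C3 bond, or the epoxidation may stall. The fallback oxygenates C3 through an anion instead of an electrophilic oxidant. It sets out from 17 and comes back at 19.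
   - Deprotonation of the C3–H next to the carbonyl (LDA, THF, −78 °C) should give the 3-lithio derivative of 17 F3.
   - Trapping with B(OMe)3 should give the dimethyl flavon-3-ylboronate F4.
   - H2O2/AcOH (0 °C → rt) oxidises the C–B bond to the flavonol 19.

3. Step 3. The second borylation may lag behind the first, protodebromination may erode material, or the electron-rich diol may be over-oxidised during the peroxide stage. The fallback forms both C–O bonds directly by copper-catalysed Ullmann-type hydroxylation. It sets out from 3 and comes back at 5.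
   - Conditions are Cu(acac)2 (cat.), an oxalamide ligand, LiOH, DMSO–H2O, 80–100 °C under argon, then acidification.
   - No oxidant is present and no new compound is made (F0).

Further compounds
F1 | step 8 | 1-[4-(benzyloxy)-2,6-dihydroxy-3,5-dimethoxyphenyl]ethan-1-one | CC(=O)c1c(O)c(OC)c(OCc2ccccc2)c(OC)c1O
F2 | step 8 | (E)-1-[4-(benzyloxy)-2,6-dihydroxy-3,5-dimethoxyphenyl]-3-[2,4-bis(benzyloxy)-5-methoxyphenyl]prop-2-en-1-one | O=C(/C=C/c1cc(OC)c(OCc2ccccc2)cc1OCc1ccccc1)c1c(O)c(OC)c(OCc2ccccc2)c(OC)c1O
F3 | step 10 | 3-lithio-5,7,2',4'-tetrakis(benzyloxy)-6,8,5'-trimethoxyflavone | [Li]c1c(-c2cc(OC)c(OCc3ccccc3)cc2OCc2ccccc2)oc2c(OC)c(OCc3ccccc3)c(OC)c(OCc3ccccc3)c2c1=O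
F4 | step 10 | dimethyl [5,7,2',4'-tetrakis(benzyloxy)-6,8,5'-trimethoxyflavon-3-yl]boronate | COB(OC)c1c(-c2cc(OC)c(OCc3ccccc3)cc2OCc2ccccc2)oc2c(OC)c(OCc3ccccc3)c(OC)c(OCc3ccccc3)c2c1=O
F0 | step 3 | none | none
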